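**Plan**

- Retrosynthesis: the C8''–pyridyl bond is cut first (B-alkyl Suzuki coupling). Then come C3–H, O2–C3 and N1–O2 of the isoxazolidine (hydride onto an oxocarbenium ion, hemiketal closure, amine oxidation). Next, C3–C1'' is cut together with a temporary N1–C3 amide bond (organolithium opening of a β-lactam), then N1–C1' (lactam N-alkylation with a pyridyltridecyl bromide made from 3-picoline), and last N1–C6a and C3–C3a in one (2+2) event.
- Enabling feature: N1 on C6a and C3 on C3a sit cis on neighbouring carbons of the cyclopentane ring. This is the imprint of the N=C unit of an isocyanate added to one face of cyclopentene. The N1–C3 bond of the resulting cis-fused azetidinone is absent from the target and is later exchanged for N1–O2–C3.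
- Forward order: the cyclopentane is bought; the azetidinone ring forms first, receives the pyridine-terminated C13 chain on nitrogen and is then cut open by oct-7-enyllithium. The isoxazolidine ring closes by N-oxidation, hemiketalisation and reduction. The second pyridine ring is attached to the C8 chain in the last step.
- Stereochemistry: cis C3a/C6a comes from the suprafacial cycloaddition, the absolute configuration from a lipase resolution of the lactam, and C3 from hydride delivery to the convex face of the bicyclic oxocarbenium ion.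

Key step: step 1

Remark: the target is read as (3S,3aS,6aR)-3-[8-(pyridin-3-yl)octyl]-1-[13-(pyridin-3-yl)tridecyl]hexahydro-1H-cyclopenta[c]isoxazole (N1, O2, C3, C3a, C4–C6, C6a), both chains saturated, with H3, H3a and H6a on one face.

**Route**

Step 1
Reactants: 1 cyclopentene; 2 chlorosulfonyl isocyanate
Product: 3 cis-7-oxo-6-azabicyclo[3.2.0]heptane-6-sulfonyl chloride (racemate)
Conditions: CH2Cl2, 0 °C to 40 °C; concentrated and used crude
Reagents that add atoms: none
Why: The electron-poor central carbon of 2 attacks the π bond of 1 and nitrogen closes onto the developing cationic carbon on the same face before any bond rotation, an asynchronous but effectively concerted (2+2) cycloaddition. The closest known reaction type is the Graf β-lactam synthesis from chlorosulfonyl isocyanate and simple alkenes. The azetidin-2-one is the only ring formed and it closes by intermolecular (2+2) cycloaddition, both ring bonds (C7–C1 and N6–C5, later C3–C3a and N1–C6a of the target) being made suprafacially on the alkene. The two new stereocentres C1 and C5 are controlled by that suprafacial delivery and by ring strain, since a trans-fused bicyclo[3.2.0]heptanone cannot form, so only the cis racemate should arise. No regio- or facial selectivity is required because cyclopentene is symmetric; the only selectivity needed is cycloaddition over ene-type formation of an unsaturated N-chlorosulfonyl amide, which the unsubstituted secondary alkene carbons and the cool, nonpolar medium should secure.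

Step 2
Reactants: 3 cis-7-oxo-6-azabicyclo[3.2.0]heptane-6-sulfonyl chloride (racemate)
Product: 4 cis-6-azabicyclo[3.2.0]heptan-7-one (racemate)
Conditions: Na2SO3, NaHCO3, H2O/CH2Cl2, 0 °C, pH 7–8
Reagents that add atoms: none
Why: Sulfite reduces the N-sulfonyl chloride to the N-sulfinate, which hydrolyses with loss of bisulfite to the free lactam (the standard reductive hydrolysis of chlorosulfonyl isocyanate adducts); near-neutral pH keeps the strained amide closed and leaves both stereocentres untouched.

Step 3
Reactants: 4 cis-6-azabicyclo[3.2.0]heptan-7-one (racemate)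
Product: 5 (1S,5R)-6-azabicyclo[3.2.0]heptan-7-one
Conditions: immobilised Candida antarctica lipase B, H2O (1 equiv), iPr2O, 60–70 °C; filter off enzyme and amino acid
Reagents that add atoms: none
Why: Lipase-catalysed enantioselective lactam hydrolysis (kinetic resolution) is expected to open only the (1R,5S) lactam to the insoluble cis amino acid, leaving in solution the (1S,5R) lactam that maps onto C3a (S) and C6a (R); no stereocentre is formed, the absolute configuration is selected.

Step 4
Reactants: 6 3-methylpyridine; 7 1,12-dibromododecane (threefold excess)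
Product: 9 3-(13-bromotridecyl)pyridine, via (pyridin-3-yl)methyllithium 8 (not isolated)
Conditions: LiN(iPr)2 (LDA, 1.05 equiv), THF, −78 °C; anion added to 7 (3 equiv), THF, −78 °C to 0 °C; chromatography, kept cold and used promptly
Reagents that add atoms: none
Why: Lateral lithiation of 3-picoline by the amide base gives picolyl anion 8, which displaces one primary bromide of 7 in an SN2 alkylation, the excess of 7 suppressing double alkylation and the cold, prompt handling of 9 limiting intermolecular N-alkylation of the pyridine by its own bromide.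

Step 5
Reactants: 5 (1S,5R)-6-azabicyclo[3.2.0]heptan-7-one; 9 3-(13-bromotridecyl)pyridine
Product: 10 (1S,5R)-6-[13-(pyridin-3-yl)tridecyl]-6-azabicyclo[3.2.0]heptan-7-one
Conditions: NaH, DMF, 0 °C to rt
Reagents that add atoms: none
Why: N-Alkylation of the lactam anion by SN2 displacement on the primary bromide of 9, a standard way to N-substitute azetidin-2-ones, forms N1–C1'; the sodium amidate is far more nucleophilic than the pyridine nitrogen and neither ring stereocentre is deprotonated under these conditions.

Step 6
Reactants: 10 (1S,5R)-6-[13-(pyridin-3-yl)tridecyl]-6-azabicyclo[3.2.0]heptan-7-one; 11 8-bromooct-1-ene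
Product: 14 1-[(1S,2R)-2-{[13-(pyridin-3-yl)tridecyl]amino}cyclopentyl]non-8-en-1-one, via oct-7-enyllithium 12 (not isolated), via lithium hemiaminal alkoxide 13 (not isolated)
Conditions: 11, Li metal (1% Na), Et2O, −10 °C; then added dropwise (1.1 equiv) to 10, THF, −78 °C; then AcOH, −78 °C, aq. NaHCO3 work-up; used at once
Reagents that add atoms: none
Why: This is ketone synthesis by organolithium addition to a tertiary amide: the strained lactam carbonyl should accept 12 at −78 °C faster than the pyridine ring does, giving tetrahedral alkoxide 13, which holds until protonation and then collapses with C–N cleavage driven by release of ring strain, so C3–C1'' is made and the temporary N1–C3 bond is broken while C3a and C6a stay cis because neither is involved.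

Step 7
Reactants: 14 1-[(1S,2R)-2-{[13-(pyridin-3-yl)tridecyl]amino}cyclopentyl]non-8-en-1-one
Product: 15 O-benzoyl-N-[(1R,2S)-2-(non-8-enoyl)cyclopentyl]-N-[13-(pyridin-3-yl)tridecyl]hydroxylamine
Conditions: dibenzoyl peroxide (1.1 equiv), K2HPO4, DMF, 0 °C to rt
Reagents that add atoms: dibenzoyl peroxide, O=C(OOC(=O)c1ccccc1)c1ccccc1
Why: Oxidation of a secondary amine with dibenzoyl peroxide (attack of nitrogen on the peroxide O–O bond) stops at the O-acylated hydroxylamine, so N1–O2 is made without over-oxidation to a nitrone, the far less nucleophilic pyridine nitrogen should not compete, and the phosphate buffer takes up the benzoic acid that would otherwise protonate the amine.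

Step 8
Reactants: 15 O-benzoyl-N-[(1R,2S)-2-(non-8-enoyl)cyclopentyl]-N-[13-(pyridin-3-yl)tridecyl]hydroxylamine
Product: 17 (3aS,6aR)-3-(oct-7-en-1-yl)-1-[13-(pyridin-3-yl)tridecyl]hexahydro-1H-cyclopenta[c]isoxazol-3-ol (both C3 epimers), via N-hydroxy amino ketone 16 (not isolated)
Conditions: K2CO3 (0.2 equiv), degassed MeOH, 0 °C; AcOH to neutral, concentrate
Reagents that add atoms: none
Why: Base-catalysed transesterification (Zemplén-type methanolysis) frees the N–OH group, which adds to the neighbouring ketone in a 5-exo-trig hemiketalisation that only the cis isomer can undergo; the C3 epimer mixture is erased in the next step.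

Step 9
Reactants: 17 (3aS,6aR)-3-(oct-7-en-1-yl)-1-[13-(pyridin-3-yl)tridecyl]hexahydro-1H-cyclopenta[c]isoxazol-3-ol
Product: 19 (3S,3aS,6aR)-3-(oct-7-en-1-yl)-1-[13-(pyridin-3-yl)tridecyl]hexahydro-1H-cyclopenta[c]isoxazole, via bicyclic oxocarbenium ion 18 (not isolated)
Conditions: Et3SiH (5 equiv), BF3·OEt2 (3.5 equiv), CH2Cl2, −78 °C to −20 °C; aq. NaHCO3 work-up
Reagents that add atoms: none
Why: In this ionic reduction of a cyclic hemiketal (Kishi-type lactol reduction), BF3 beyond the equivalent bound by the pyridine nitrogen ionises C3–OH to oxocarbenium ion 18 and Et3SiH should deliver hydride to its convex face, anti to the C3a–C4 bond, placing H3 cis to H3a and H6a and the chain endo, which is the (3S) configuration.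

Step 10
Reactants: 19 (3S,3aS,6aR)-3-(oct-7-en-1-yl)-1-[13-(pyridin-3-yl)tridecyl]hexahydro-1H-cyclopenta[c]isoxazole; 20 3-bromopyridine
Product: 22 pyrinodemin B, (3S,3aS,6aR)-3-[8-(pyridin-3-yl)octyl]-1-[13-(pyridin-3-yl)tridecyl]hexahydro-1H-cyclopenta[c]isoxazole, via B-alkyl-9-BBN adduct 21 (not isolated)
Conditions: 9-BBN (3 equiv), THF, rt to 50 °C; then aq. K3PO4, 20 (1.2 equiv), Pd(dppf)Cl2 (10 mol %), DMF, 60 °C
Reagents that add atoms: none
Why: Anti-Markovnikov hydroboration of the terminal alkene with 9-BBN (in excess because the pyridine nitrogen reversibly binds one equivalent) followed by B-alkyl Suzuki–Miyaura coupling (oxidative addition of 20 to zerovalent palladium, base-assisted alkyl transfer from boron, reductive elimination) forms the last CH2–pyridyl bond and leaves the three sp3 stereocentres and the N–O bond untouched.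

**Compound list**

1 | cyclopentene | C1=CCCC1 | starting material
2 | chlorosulfonyl isocyanate | O=C=NS(=O)(=O)Cl | starting material
3 | cis-7-oxo-6-azabicyclo[3.2.0]heptane-6-sulfonyl chloride, racemate, (1S,5R) enantiomer drawn | O=C1N(S(=O)(=O)Cl)[C@@H]2CCC[C@H]12 | intermediate
4 | cis-6-azabicyclo[3.2.0]heptan-7-one, racemate, (1S,5R) enantiomer drawn | O=C1N[C@@H]2CCC[C@H]12 | intermediate
5 | (1S,5R)-6-azabicyclo[3.2.0]heptan-7-one | O=C1N[C@@H]2CCC[C@H]12 | intermediate
6 | 3-methylpyridine | Cc1cccnc1 | starting material
7 | 1,12-dibromododecane | BrCCCCCCCCCCCCBr | starting material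
8 | (pyridin-3-yl)methyllithium | [Li]Cc1cccnc1 | intermediate
9 | 3-(13-bromotridecyl)pyridine | BrCCCCCCCCCCCCCc1cccnc1 | intermediate
10 | (1S,5R)-6-[13-(pyridin-3-yl)tridecyl]-6-azabicyclo[3.2.0]heptan-7-one | O=C1N(CCCCCCCCCCCCCc3cccnc3)[C@@H]2CCC[C@H]12 | intermediate
11 | 8-bromooct-1-ene | C=CCCCCCCBr | starting material
12 | oct-7-enyllithium | [Li]CCCCCCC=C | intermediate
13 | lithium (1S,5R)-7-(oct-7-en-1-yl)-6-[13-(pyridin-3-yl)tridecyl]-6-azabicyclo[3.2.0]heptan-7-olate (C7 undefined) | [Li+].[O-]C1(CCCCCCC=C)N(CCCCCCCCCCCCCc3cccnc3)[C@@H]2CCC[C@H]12 | intermediate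
14 | 1-[(1S,2R)-2-{[13-(pyridin-3-yl)tridecyl]amino}cyclopentyl]non-8-en-1-one | C=CCCCCCCC(=O)[C@H]1CCC[C@H]1NCCCCCCCCCCCCCc2cccnc2 | intermediate
15 | O-benzoyl-N-[(1R,2S)-2-(non-8-enoyl)cyclopentyl]-N-[13-(pyridin-3-yl)tridecyl]hydroxylamine | C=CCCCCCCC(=O)[C@H]1CCC[C@H]1N(OC(=O)c2ccccc2)CCCCCCCCCCCCCc3cccnc3 | intermediate
16 | 1-[(1S,2R)-2-{hydroxy[13-(pyridin-3-yl)tridecyl]amino}cyclopentyl]non-8-en-1-one | C=CCCCCCCC(=O)[C@H]1CCC[C@H]1N(O)CCCCCCCCCCCCCc2cccnc2 | intermediate
17 | (3aS,6aR)-3-(oct-7-en-1-yl)-1-[13-(pyridin-3-yl)tridecyl]hexahydro-1H-cyclopenta[c]isoxazol-3-ol (C3 epimers) | c1cncc(CCCCCCCCCCCCCN2OC(O)(CCCCCCC=C)[C@H]3CCC[C@H]32)c1 | intermediate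
18 | (3aS,6aR)-3-(oct-7-en-1-yl)-1-[13-(pyridin-3-yl)tridecyl]-bicyclic oxocarbenium ion (C3=O2 cation) | c1cncc(CCCCCCCCCCCCCN2[O+]=C(CCCCCCC=C)[C@H]3CCC[C@H]32)c1 | intermediate
19 | (3S,3aS,6aR)-3-(oct-7-en-1-yl)-1-[13-(pyridin-3-yl)tridecyl]hexahydro-1H-cyclopenta[c]isoxazole | c1cncc(CCCCCCCCCCCCCN2O[C@@H](CCCCCCC=C)[C@H]3CCC[C@H]32)c1 | intermediate
20 | 3-bromopyridine | Brc1cccnc1 | starting material
21 | (3S,3aS,6aR)-3-[8-(9-borabicyclo[3.3.1]nonan-9-yl)octyl]-1-[13-(pyridin-3-yl)tridecyl]hexahydro-1H-cyclopenta[c]isoxazole | c1cncc(CCCCCCCCCCCCCN2O[C@@H](CCCCCCCCB4C5CCCC4CCC5)[C@H]3CCC[C@H]32)c1 | intermediate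
22 | pyrinodemin B, (3S,3aS,6aR)-3-[8-(pyridin-3-yl)octyl]-1-[13-(pyridin-3-yl)tridecyl]hexahydro-1H-cyclopenta[c]isoxazole | c1cncc(CCCCCCCCCCCCCN2O[C@@H](CCCCCCCCc3cccnc3)[C@H]3CCC[C@H]32)c1 | target

**Step count**

Total: 10 steps. Longest linear sequence: 9 steps (1, 2, 3, 5, 6, 7, 8, 9, 10); step 4 is a one-step side branch.

**Steps most likely to fail**

Step 6. The organolithium may add to C2 or C6 of the pyridine ring instead of the lactam carbonyl. The tetrahedral alkoxide may also collapse before the quench and take up a second equivalent, or the lactam may be enolised instead of attacked. Finally, the free cis amino ketone may epimerise or lose the amine by β-elimination during work-up. The fallback sets out from 10 and returns at 14; it exchanges the lactam for a Weinreb amide and the organolithium for a Grignard reagent, which does not add to pyridines. Acid methanolysis of 10 (HCl, MeOH, reflux; NaHCO3) should give methyl (1S,2R)-2-{[13-(pyridin-3-yl)tridecyl]amino}cyclopentane-1-carboxylate F1. Treatment with N,O-dimethylhydroxylamine hydrochloride and iPrMgCl (THF, −20 °C) should convert it into (1S,2R)-N-methoxy-N-methyl-2-{[13-(pyridin-3-yl)tridecyl]amino}cyclopentane-1-carboxamide F2. Bromide 11 and Mg turnings in THF give oct-7-enylmagnesium bromide F3. Addition of F3 in excess to F2 (THF, −20 °C to 0 °C; cold dilute aqueous HCl quench, then NaHCO3) then gives 14, since the chelated Weinreb adduct does not take up a second organometallic.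

Step 9. Ionisation may be weak because the Lewis acid is held by the pyridine and hydroxylamine nitrogens, the hemiketal may open to the hydroxylamino ketone and eliminate, or hydride may attack both faces of the cation. The fallback sets out from 15 and returns at 19; it replaces cation reduction by an SN2 ring closure. Reagent-controlled reduction of the ketone with catecholborane (in excess, the pyridine nitrogen binding the first equivalent) and (S)-2-methyl-CBS-oxazaborolidine (toluene, −78 °C; catecholborane spares the terminal alkene) is expected to give O-benzoyl-N-{(1R,2S)-2-[(1R)-1-hydroxynon-8-en-1-yl]cyclopentyl}-N-[13-(pyridin-3-yl)tridecyl]hydroxylamine F4. Mesylation (MsCl, Et3N, CH2Cl2, 0 °C) gives (1R)-1-[(1S,2R)-2-{(benzoyloxy)[13-(pyridin-3-yl)tridecyl]amino}cyclopentyl]non-8-en-1-yl methanesulfonate F5. K2CO3 in MeOH then removes the benzoate, and the hydroxylamine oxygen displaces the mesylate (5-exo-tet, inversion at C3) to give 19.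

Step 7. Nitrogen may be benzoylated instead of oxygenated, or the β-amino ketone may eliminate under the buffered conditions. The fallback sets out from 14 and returns at 17; it replaces peroxide oxidation by the cyanoethylation, N-oxidation and Cope elimination sequence. Conjugate addition of 14 to acrylonitrile (MeOH, rt) should give 3-{[(1R,2S)-2-(non-8-enoyl)cyclopentyl][13-(pyridin-3-yl)tridecyl]amino}propanenitrile F6. mCPBA (1 equiv, CH2Cl2, −78 °C) oxidises the trialkylamine, far faster than the pyridine nitrogen or the terminal alkene, to 3-{[(1R,2S)-2-(non-8-enoyl)cyclopentyl][13-(pyridin-3-yl)tridecyl]amino}propanenitrile N-oxide F7. On warming, F7 should lose acrylonitrile by Cope elimination towards the acidified cyanoethyl hydrogens to give 16, which closes to 17.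

**Further compounds**

F1 | step 6 | methyl (1S,2R)-2-{[13-(pyridin-3-yl)tridecyl]amino}cyclopentane-1-carboxylate | COC(=O)[C@H]1CCC[C@H]1NCCCCCCCCCCCCCc2cccnc2
F2 | step 6 | (1S,2R)-N-methoxy-N-methyl-2-{[13-(pyridin-3-yl)tridecyl]amino}cyclopentane-1-carboxamide | CON(C)C(=O)[C@H]1CCC[C@H]1NCCCCCCCCCCCCCc2cccnc2
F3 | step 6 | oct-7-enylmagnesium bromide | C=CCCCCCC[Mg]Br
F4 | step 9 | O-benzoyl-N-{(1R,2S)-2-[(1R)-1-hydroxynon-8-en-1-yl]cyclopentyl}-N-[13-(pyridin-3-yl)tridecyl]hydroxylamine | C=CCCCCCC[C@@H](O)[C@H]1CCC[C@H]1N(OC(=O)c2ccccc2)CCCCCCCCCCCCCc3cccnc3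
F5 | step 9 | (1R)-1-[(1S,2R)-2-{(benzoyloxy)[13-(pyridin-3-yl)tridecyl]amino}cyclopentyl]non-8-en-1-yl methanesulfonate | C=CCCCCCC[C@@H](OS(C)(=O)=O)[C@H]1CCC[C@H]1N(OC(=O)c2ccccc2)CCCCCCCCCCCCCc3cccnc3
F6 | step 7 | 3-{[(1R,2S)-2-(non-8-enoyl)cyclopentyl][13-(pyridin-3-yl)tridecyl]amino}propanenitrile | C=CCCCCCCC(=O)[C@H]1CCC[C@H]1N(CCC#N)CCCCCCCCCCCCCc2cccnc2
F7 | step 7 | 3-{[(1R,2S)-2-(non-8-enoyl)cyclopentyl][13-(pyridin-3-yl)tridecyl]amino}propanenitrile N-oxide | C=CCCCCCCC(=O)[C@H]1CCC[C@H]1[N+]([O-])(CCC#N)CCCCCCCCCCCCCc2cccnc2
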